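**Root ratio.** The ratio of monomer in chains at 80.0 min, alpha run over beta run, reads 1.26, and the square root of the ratio of their initiator loadings is 1.25. Scaled by that root from the beta run, the flask should hold 28.5% of its free monomer charge in chains at 80 min. But this rests on one ratio, and each reading scatters by 0.5 percentage points.

all flasks: free monomer 0.050 M
- beta: initiator 14 mol%; run made earlier
- alpha: initiator 22 mol%; run made earlier
- flask: initiator 10 mol%; time 80 min

| run | time / min | monomer in chains / % | free monomer / % |
|---|---|---|---|
| beta | 12.0 | 2.1 | 98.2 |
| beta | 25.0 | 6.6 | 92.8 |
| beta | 30.0 | 9.0 | 90.5 |
| beta | 50.0 | 19.0 | 81.3 |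
| beta | 60.0 | 24.3 | 77.1 |
| beta | 80.0 | 33.7 | 67.0 |
| alpha | 6.00 | 1.3 | 98.5 |
| alpha | 10.0 | 2.4 | 97.1 |
| alpha | 15.0 | 4.5 | 95.1 |
| alpha | 25.0 | 10.7 | 89.9 |
| alpha | 30.0 | 13.9 | 86.5 |
| alpha | 50.0 | 26.2 | 73.6 |
| alpha | 80.0 | 42.3 | 58.2 |

(each reading ± 0.5 percentage points)

- the average divides the monomer in chains by the number of chains begun, living and dead together
- steps under discussion: free monomer + initiator -> living end + monomer in chains; free monomer + living end -> monomer in chains + living end; 2 living end -> dead end
- the earlier runs do not show the number of chains; that part of a forecast is a guess

1. whether the average number of monomer units in a chain (chains begun, living or dead) reaches 3.0 by 80 min (yes / no)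
2. average number of monomer units in a chain (chains begun, living or dead) at 80 min

**Counting turnovers.** By the first step, each chain begun takes one initiator. The flask therefore should reach 2.85 turnovers per initiator charged, meaning monomer in chains as a fraction of the free monomer charge, divided by the loading. The average length (number-average degree of polymerisation) is turnovers divided by the fraction of initiator spent. The objection: the turnovers stand below the 3.0 wanted, so the length passes it with under 95.0% spent, and the earlier runs do not show that fraction.

**Spent initiator.** A chain holds at least one unit, so the fraction spent at the first alpha reading is, as read, at most uptake over loading, 5.91%. Taking the first step as first order in initiator, the fractional loss per equal interval is independent of loading and does not grow as free monomer falls, so repeating it gives an estimated ceiling of 55.6% by 80 min. But that reading is 1.3%, with a scatter of 0.5 points. The first beta reading, 2.1%, gives 15.0% at 12.0 min and a ceiling of 66.2%. The flask's estimated floor is then 4.31, above 3.0. This reckoning, scatter included, says yes and gives an estimate of a floor, not a value.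

**The forecast.** The forecast answers yes and puts the length at 7.5, within 4.5 to 15, adding: “This is poorly fixed because the intercept is noisy”.

**The flask.** The simulated flask answers yes, with a length of 10.6.

    free monomer + initiator → living end + monomer in chains (k = 0.0816 L mol⁻¹ min⁻¹)
    free monomer + living end → monomer in chains + living end, rate k2*[living end]*[free monomer] (k = 7.10 L mol⁻¹ min⁻¹)
    2 living end → dead end (k = 12.5 L mol⁻¹ min⁻¹)

**The count again.** At 80.0 min the flask holds 26.7% of its free monomer charge in chains, which is 2.67 turnovers against the 2.85 carried, and it has spent 25.1% of its initiator, so the quotient is 10.6. The hour of the reading matters. At 800 min, ten times the asked time, the flask stands at 8.92 turnovers with 65.9% of its initiator spent, and the length is 13.5.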